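All constants belong to no real substance; the result is computed.

The ratio of target to intermediate is the number to find first, because the other products can be counted from it.

- amber: substrate 5.0 mM; partner 6.00 mM; protic impurity 1.00 mM; time 20 s
- grey: substrate 5.0 mM; partner 12.0 mM; protic impurity 1.00 mM; time 20 s

    substrate + partner → intermediate + released group (k1 = 17 /M/s)
    intermediate ⇌ target (K2 = 1.2, k2 = 0.13 /s)
    intermediate ⇌ isomer of the product (K3 = 6.3, k3 = 0.076 /s)
    target → over-reaction product (k4 = 0.15 /s)
    partner + protic impurity → quenched reagent (k5 = 17 /M/s)

- which of the two there is more of at the end, amber (isomer of the product / target)
- which of the two there is more of at the end, grey (isomer of the product / target)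
- amount of target at the end, in percent of the substrate charged, amber
- amount of target at the end, in percent of the substrate charged, grey

Partner meets substrate and impurity with equal constants, 17 /M/s and 17 /M/s, so these two keep the same remaining fraction. In amber the partner charge equals the two together, so partner keeps that fraction too, and second-order decay gives a converted fraction of 0.671 at 20 s. The surplus partner in grey gives 0.930.

Now two extremes. Without drain, target equilibrates with intermediate at ratio 1.2. With the drain at full effect, target sits in a quasi-steady state: inflow from intermediate balances return plus over-reaction, and the ratio is 0.503. My reckoning takes the second, because target relaxes with a half-life of 2.68 s, short against 20 s. Where intermediate falls, target lags somewhat above this ratio.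

Hold intermediate and target at their end values through the run. Each unit of target then stands beside the inverse ratio of intermediate, that amount times 1.52 of isomer, and 3.00 of over-reaction product. The isomer's way back is ignored, its half-life of 57.5 s being long against 20 s. The sum, target included, is the conversion count, the converted substrate per unit of target: 9.01. Partner does not enter it. So target should be 7.45 % in amber and 10.3 % in grey. Reckoned this way, isomer over target comes to 3.02 in both flasks, and still 1.27 at the undrained extreme, so my reckoning puts isomer ahead.

The forecast names isomer of the product for amber and isomer of the product for grey, with 8.2 % and 10.3 % of target, reasoning that “the strongly favoured, slowly reversing isomer accumulates”. Its amber figure stands above mine; its grey figure matches mine.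

The simulation gives isomer of the product ahead in amber, 23.5 % against 8.08 %, and isomer of the product ahead in grey, 34.2 % against 10.3 %. Grey's step to target had half its turnover behind it by 7.50 s, and from 10.0 s to 20.0 s target fell from 14.5 % to 10.3 % while isomer rose from 20.7 % to 34.2 %. For grey read at 12 s the conversion count is reckoned at 6.60, which gives 12.5 % of target, and that flask holds 14.3 %.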